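**Retrosynthetic overview**
1. Ring C (the pyranone) is closed last by forming the O1–C2 bond (a C–O bond) on an acyclic, fully MOM-protected α-aryl enaminone; the same pot frees the four phenols.
2. The enaminone is a deoxybenzoin plus one carbon at the formyl oxidation level (DMF-DMA).
3. The deoxybenzoin is cut at C3–C1′ into a ring A methyl ketone and a ring B aryl bromide (palladium-catalysed enolate arylation).
4. The ring B bromide comes from 4,6-dibromoresorcinol (MOM protection, one Br/Li exchange, prenylation); the ring A ketone comes from 2′,6′-dihydroxy-4′-methoxyacetophenone (MOM protection).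
5. Ring order: rings A and B are bought as benzenes; ring C is the only ring made, in the final step.

Assumption: the target is achiral (no stereocentre, no E/Z-defined alkene), so no enantiocontrol is needed; all starting materials are taken as catalogue chemicals.

**Step 1**
Reactants: 1 4,6-dibromobenzene-1,3-diol (4,6-dibromoresorcinol)
Product: 2 1,5-dibromo-2,4-bis(methoxymethoxy)benzene
Conditions: MOMCl (2.5 equiv), K2CO3 (3 equiv), acetone, 0 °C to rt
Reagents that add atoms: chloromethyl methyl ether (MOMCl), COCCl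
Why: Williamson-type O-alkylation of the two acidic phenols gives the bis-MOM acetal, which tolerates organolithium and palladium chemistry and stabilises the ortho-lithio species of the next step; no stereocentre is formed.

**Step 2**
Reactants: 2 1,5-dibromo-2,4-bis(methoxymethoxy)benzene, 3 1-bromo-3-methylbut-2-ene (prenyl bromide)
Product: 5 1-bromo-2,4-bis(methoxymethoxy)-5-(3-methylbut-2-en-1-yl)benzene, via aryllithium 4 (not isolated)
Conditions: n-BuLi (1.05 equiv), THF, −78 °C; then CuBr·SMe2 (20 mol%), 3 (1.3 equiv), −78 °C to rt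
Reagents that add atoms: none
Why: Bromine–lithium exchange on the symmetrical dibromide stops after one exchange at −78 °C, and copper-catalysed SN2 allylic substitution of prenyl bromide by the aryl anion places the 3-methylbut-2-enyl group para to the future 2′-oxygen while the second bromide is kept as the coupling handle; no stereocentre is formed.

**Step 3**
Reactants: 6 1-(2,6-dihydroxy-4-methoxyphenyl)ethan-1-one
Product: 8 1-[4-methoxy-2,6-bis(methoxymethoxy)phenyl]ethan-1-one, via disodium bis-phenoxide 7 (not isolated)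
Conditions: NaH (2.2 equiv), DMF, 0 °C; then MOMCl (2.4 equiv), 0 °C to rt
Reagents that add atoms: chloromethyl methyl ether (MOMCl), COCCl
Why: Double deprotonation breaks the phenol–carbonyl hydrogen bonds so that both chelated hydroxyls undergo Williamson O-alkylation, masking ring A for the enolate coupling; no stereocentre is formed.

**Step 4**
Reactants: 8 1-[4-methoxy-2,6-bis(methoxymethoxy)phenyl]ethan-1-one, 5 1-bromo-2,4-bis(methoxymethoxy)-5-(3-methylbut-2-en-1-yl)benzene
Product: 9 1-[4-methoxy-2,6-bis(methoxymethoxy)phenyl]-2-[2,4-bis(methoxymethoxy)-5-(3-methylbut-2-en-1-yl)phenyl]ethan-1-one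
Conditions: Pd2(dba)3 (2 mol%), XPhos (5 mol%), NaOt-Bu (2.2 equiv), toluene, 70–80 °C; 8 in slight excess (1.2 equiv)
Reagents that add atoms: none
Why: Buchwald–Hartwig-type ketone α-arylation, in which oxidative addition of bromide 5 to zerovalent palladium, transmetalation with the sodium enolate of 8 and C–C reductive elimination from the bulky XPhos complex give the deoxybenzoin, with the ortho substituents on both aryl rings suppressing diarylation; no stereocentre is formed.

**Step 5**
Reactants: 9 1-[4-methoxy-2,6-bis(methoxymethoxy)phenyl]-2-[2,4-bis(methoxymethoxy)-5-(3-methylbut-2-en-1-yl)phenyl]ethan-1-one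
Product: 10 (E)-3-(dimethylamino)-1-[4-methoxy-2,6-bis(methoxymethoxy)phenyl]-2-[2,4-bis(methoxymethoxy)-5-(3-methylbut-2-en-1-yl)phenyl]prop-2-en-1-one
Conditions: DMF-DMA (5 equiv), toluene, 100 °C
Reagents that add atoms: N,N-dimethylformamide dimethyl acetal (DMF-DMA), COC(OC)N(C)C
Why: Enaminone condensation of the doubly activated benzylic methylene with DMF-DMA installs C2 of the future pyranone at the formyl oxidation level, so no later oxidation that could touch the prenyl group is needed, and with no free phenol present there is no O-methylation; the E and Z forms of the push–pull alkene interconvert and no stereocentre is formed.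

**Step 6**
Reactants: 10 (E)-3-(dimethylamino)-1-[4-methoxy-2,6-bis(methoxymethoxy)phenyl]-2-[2,4-bis(methoxymethoxy)-5-(3-methylbut-2-en-1-yl)phenyl]prop-2-en-1-one
Product: 14 3-[2,4-dihydroxy-5-(3-methylbut-2-en-1-yl)phenyl]-5-hydroxy-7-methoxy-4H-chromen-4-one (isopoegin B), via magnesium phenoxide 11 (not isolated), via tris-MOM isoflavone 12 (not isolated), via bis-MOM isoflavone 13 (not isolated)
Conditions: MgBr2·OEt2 (3 equiv), CH2Cl2, 0 °C to rt; then MeOH, 3 M HCl, 45 °C
Reagents that add atoms: none
Why: Proposed new method: chelation-gated dealkylative oxa-annulation, in which divalent magnesium held between the vinylogous-amide carbonyl and a ring A ortho MOM oxygen lets bromide remove only that acetal, the resulting magnesium phenoxide closes ring C by 6-endo addition–elimination at the enaminone β-carbon (O1–C2 bond, loss of dimethylamine) before the non-chelated ring B 2′-O-MOM group can be unmasked and divert the cascade to a 3-aroylbenzofuran, the peri 5-O-MOM group is then cleaved by the same chelation at the chromone carbonyl, and methanolic HCl finally removes the two ring B acetals; the closest known reaction types are MgBr2-mediated cleavage of ether protecting groups ortho to a carbonyl and the acid-triggered cyclisation of 2-hydroxyaryl enaminones to chromones; no stereocentre is formed.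

**Compound list**
1 | 4,6-dibromobenzene-1,3-diol (4,6-dibromoresorcinol) | Oc1cc(O)c(Br)cc1Br | starting material
2 | 1,5-dibromo-2,4-bis(methoxymethoxy)benzene | COCOc1cc(OCOC)c(Br)cc1Br | intermediate
3 | 1-bromo-3-methylbut-2-ene (prenyl bromide) | CC(C)=CCBr | starting material
4 | [5-bromo-2,4-bis(methoxymethoxy)phenyl]lithium | [Li]c1cc(Br)c(OCOC)cc1OCOC | intermediate
5 | 1-bromo-2,4-bis(methoxymethoxy)-5-(3-methylbut-2-en-1-yl)benzene | COCOc1cc(OCOC)c(CC=C(C)C)cc1Br | intermediate
6 | 1-(2,6-dihydroxy-4-methoxyphenyl)ethan-1-one | CC(=O)c1c(O)cc(OC)cc1O | starting material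
7 | disodium 2-acetyl-5-methoxybenzene-1,3-diolate | [Na+].[Na+].CC(=O)c1c([O-])cc(OC)cc1[O-] | intermediate
8 | 1-[4-methoxy-2,6-bis(methoxymethoxy)phenyl]ethan-1-one | CC(=O)c1c(OCOC)cc(OC)cc1OCOC | intermediate
9 | 1-[4-methoxy-2,6-bis(methoxymethoxy)phenyl]-2-[2,4-bis(methoxymethoxy)-5-(3-methylbut-2-en-1-yl)phenyl]ethan-1-one | COCOc1cc(OC)cc(OCOC)c1C(=O)Cc1cc(CC=C(C)C)c(OCOC)cc1OCOC | intermediate
10 | (E)-3-(dimethylamino)-1-[4-methoxy-2,6-bis(methoxymethoxy)phenyl]-2-[2,4-bis(methoxymethoxy)-5-(3-methylbut-2-en-1-yl)phenyl]prop-2-en-1-one | CN(C)/C=C(/C(=O)c1c(OCOC)cc(OC)cc1OCOC)c1cc(CC=C(C)C)c(OCOC)cc1OCOC | intermediate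
11 | bromomagnesium 2-[(E)-3-(dimethylamino)-2-[2,4-bis(methoxymethoxy)-5-(3-methylbut-2-en-1-yl)phenyl]prop-2-enoyl]-5-methoxy-3-(methoxymethoxy)phenolate | CN(C)/C=C(/C(=O)c1c(O[Mg]Br)cc(OC)cc1OCOC)c1cc(CC=C(C)C)c(OCOC)cc1OCOC | intermediate
12 | 7-methoxy-5-(methoxymethoxy)-3-[2,4-bis(methoxymethoxy)-5-(3-methylbut-2-en-1-yl)phenyl]-4H-chromen-4-one | COCOc1cc(OC)cc2occ(-c3cc(CC=C(C)C)c(OCOC)cc3OCOC)c(=O)c12 | intermediate
13 | 5-hydroxy-7-methoxy-3-[2,4-bis(methoxymethoxy)-5-(3-methylbut-2-en-1-yl)phenyl]-4H-chromen-4-one | COc1cc(O)c2c(=O)c(-c3cc(CC=C(C)C)c(OCOC)cc3OCOC)coc2c1 | intermediate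
14 | 3-[2,4-dihydroxy-5-(3-methylbut-2-en-1-yl)phenyl]-5-hydroxy-7-methoxy-4H-chromen-4-one (isopoegin B) | COc1cc(O)c2c(=O)c(-c3cc(CC=C(C)C)c(O)cc3O)coc2c1 | target

**Step count and risks**
Total step count: 6. Longest linear sequence: 5 (steps 1, 2, 4, 5, 6).

Most likely to fail, first: step 6, the proposed annulation. The gate may leak: if the ring B 2′-O-MOM group is lost or its ether oxygen attacks the activated enaminone before ring C closes, a 3-aroylbenzofuran forms. MOM cleavage by MgBr2·OEt2 may also be slow, and the acid stage can cyclise the prenyl group onto the 4′-hydroxyl (a 2,2-dimethylchroman). The fallback uses only known reactions, sets out from 6 and 5 and rejoins the route at 13. Ketone 6 is condensed with DMF-DMA to the enaminone (E)-3-(dimethylamino)-1-(2,6-dihydroxy-4-methoxyphenyl)prop-2-en-1-one F1. Iodine in MeOH cyclises it, again through the O1–C2 bond, to 5-hydroxy-3-iodo-7-methoxy-4H-chromen-4-one F2. Bromide 5 is borylated (B2pin2, PdCl2(dppf), KOAc, dioxane, 85 °C) to 2-[2,4-bis(methoxymethoxy)-5-(3-methylbut-2-en-1-yl)phenyl]-4,4,5,5-tetramethyl-1,3,2-dioxaborolane F3. Suzuki–Miyaura coupling of F2 with F3 (PdCl2(dppf), Na2CO3, DMF–H2O, 80 °C) gives 13, and 3 M HCl in MeOH at 45 °C (second stage of step 6) then gives 14.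

Second: step 4, the enolate arylation. Both partners are ortho-disubstituted and electron-rich, so oxidative addition and reductive elimination may be slow, and alkoxide base with a palladium hydride could move the prenyl double bond into conjugation. The fallback sets out from 8 and 5 and rejoins at 10, bypassing the deoxybenzoin. Ketone 8 is condensed with DMF-DMA to (E)-3-(dimethylamino)-1-[4-methoxy-2,6-bis(methoxymethoxy)phenyl]prop-2-en-1-one F4. NIS in CH2Cl2 iodinates the nucleophilic α-carbon to (Z)-3-(dimethylamino)-2-iodo-1-[4-methoxy-2,6-bis(methoxymethoxy)phenyl]prop-2-en-1-one F5. Suzuki–Miyaura coupling of F5 with the boronate F3, made from 5 as above (Pd(PPh3)4, K3PO4, dioxane–H2O, 90 °C), gives 10 directly.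

Third: step 2, the mono-exchange and prenylation. Copper-mediated attack at the tertiary end of prenyl bromide (SN2′) would give the 1,1-dimethylallyl isomer, and over-exchange or butylation by 1-bromobutane would cost material. The fallback sets out from 2 and rejoins at 5. The same exchange (via 4) is quenched with allyl bromide, which has no regiochemical ambiguity, to give 1-bromo-2,4-bis(methoxymethoxy)-5-(prop-2-en-1-yl)benzene F6. Cross-metathesis of F6 with 2-methylbut-2-ene (second-generation Grubbs catalyst RuCl2(=CHPh)(PCy3)(H2IMes), CH2Cl2, 40 °C) gives 5.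

**Further compounds**
F1 | step 6 | (E)-3-(dimethylamino)-1-(2,6-dihydroxy-4-methoxyphenyl)prop-2-en-1-one | CN(C)/C=C/C(=O)c1c(O)cc(OC)cc1O
F2 | step 6 | 5-hydroxy-3-iodo-7-methoxy-4H-chromen-4-one | COc1cc(O)c2c(=O)c(I)coc2c1
F3 | step 6 | 2-[2,4-bis(methoxymethoxy)-5-(3-methylbut-2-en-1-yl)phenyl]-4,4,5,5-tetramethyl-1,3,2-dioxaborolane | CC1(C)OB(OC1(C)C)c1cc(CC=C(C)C)c(OCOC)cc1OCOC
F4 | step 4 | (E)-3-(dimethylamino)-1-[4-methoxy-2,6-bis(methoxymethoxy)phenyl]prop-2-en-1-one | CN(C)/C=C/C(=O)c1c(OCOC)cc(OC)cc1OCOC
F5 | step 4 | (Z)-3-(dimethylamino)-2-iodo-1-[4-methoxy-2,6-bis(methoxymethoxy)phenyl]prop-2-en-1-one | CN(C)/C=C(/C(=O)c1c(OCOC)cc(OC)cc1OCOC)I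
F6 | step 2 | 1-bromo-2,4-bis(methoxymethoxy)-5-(prop-2-en-1-yl)benzene | C=CCc1cc(Br)c(OCOC)cc1OCOC
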